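## The problem

The target is a 2,3-dihydro-1-benzofuran: a benzene ring fused through C3a–C7a to a five-membered ring that holds O1, C2 and C3. C2 carries a 3-oxoprop-1-en-2-yl group (a 2-substituted acrolein), C3 carries an acetate trans to it, and C5, para to O1, carries an (R)-1-hydroxyethyl group esterified with angelic acid. C2 and C3 are neighbours, so one can control the other. The side-chain centre lies across the arene and can neither direct nor be directed by the ring centres, so it needs its own reagent-controlled step and the ring pair needs a catalyst. The groups are fragile together: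

- The enal has its allylic carbon (C2) bound to an aryloxy leaving group, so nucleophiles can add to the CH2 terminus and open the ring, and alkaline peroxide would epoxidise it.
- The C3 acetate is benzylic and can be lost with the C2 hydrogen to give an aromatic benzofuran.
- The side-chain ester is para-alkoxybenzylic and ionises under acid.
- The Z-configured angelate isomerises to the tiglate under base or nucleophilic catalysis.

The aldehyde therefore has to appear last and the angelate late. The feature that allows a short route is that C3 is at the oxidation level of an aldehyde carbon ortho to the phenolic oxygen, while C2 is both the carbon bound to O1 and the allylic terminus of a 1,1-disubstituted alkene. An aryl allenyl ether O1–CH=C=CH2 next to an ortho aldehyde holds all of these atoms, and boron on the central allene carbon is a stable stand-in, one carbon short, for the formyl group.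

## Retrosynthesis

**Aldehyde last.** Target 19 is traced to the primary allylic alcohol 18; no skeletal bond is cut. Carrying the enal through two acylations and a desilylation would expose it to amines, fluoride and heat, whereas 18 is inert to all of them. The forward step only has to oxidise a primary allylic alcohol beside two esters.

**The formyl carbon.** The C–CH2OH bond of 18 is cut to give the alkenyl boronate 16. The forward reaction is a Matteson homologation to the allylboronate 17 followed by C–B oxidation. The shorter alternative, insertion of CHCl and oxidation directly to the aldehyde, would generate a 2-substituted acrolein in alkaline peroxide, where Weitz–Scheffer epoxidation is expected, so the alcohol level is chosen. The price is that the carbenoid must pick boron over two ester carbonyls.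

**The two esters.** The angelate C–O bond of 16 is cut to alcohol 13 and angelic acid 14, joined through the mixed anhydride 15. Alcohol 13 comes from silyl ether 12. The angelate cannot be present earlier, because alkoxide, organolithium and copper boryl reagents would isomerise it or add to it. A TBS ether survives all three and comes off beside the acetate and the boronate.

**C3 with inversion.** The C3–O bond of acetate 12 is cut to the cis alcohol 11, with a Mitsunobu reaction with acetic acid as the forward step. The reasoning is that borylcupration of a monosubstituted allene gives the Z-allylcopper, and a closed transition state from that geometry gives the cis ring. The inversion then costs no extra step, since the acetate has to be installed anyway.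

**The ring (key disconnection).** In 11 the C2–C3 bond and the C–B bond are cut together, giving the allenyl ether aldehyde 8 and bis(pinacolato)diboron 9. The forward step passes through the O-boryl ether 10. Against an O1–C2 or a C7a–O1 closure, this cut removes the ring, both ring stereocentres and the marked alkene carbon in one operation. The precursor is an achiral-at-ring benzaldehyde. The forward reaction must borylate the allene and not the aldehyde, close through the oxygen-bearing carbon, and fix C2 by the ligand alone.

**Formyl group and allene.** The aryl–CHO bond of 8 is cut to aryl bromide 6 through aryllithium 7. The allene of 6 comes from the propargyl ether 5 by base-mediated isomerisation. The isomerisation is placed before the metalation because a terminal alkyne would quench the organolithium.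

**Side-chain centre and ether.** Silyl ether 5 comes from alcohol 4, alcohol 4 from ketone 3 by asymmetric transfer hydrogenation, and 3 from commercial 1 and 2 by O-alkylation. The stereocentre is set on a simple aryl methyl ketone, the best substrate class for this reduction.

## Roads not taken

**Alternative 1:** The cut is O1–C2, made by ring contraction of a chroman. The precursor is the trans-4-acetoxy-2,2-dimethylchroman-3-ol A1, obtained from a 2,2-dimethylchromene by asymmetric epoxidation and opening at C4. In the forward step, Tf2O activates the C3 hydroxyl, the ring oxygen displaces the triflate from the rear and leaves the CMe2 carbon, and proton loss gives the 2-isopropenyl dihydrobenzofuran A2.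
- Merits: the epoxidation of this chromene type is very dependable, one epoxide sets both ring centres, the aryl ketone is carried unprotected, and the sequence is about two steps shorter.
- Weak points: the isopropenyl group is one oxidation level short, so the aldehyde carbon must be found by late SeO2 allylic oxidation in a molecule that also has the C2 hydrogen and the angelate methyl groups. The cation left on the CMe2 carbon after the oxygen shift can also lose the C2 proton, giving an enol ether, or be trapped. The benzylic acetate may ionise under Tf2O.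
- Comparison: in step count and in precedent for every reaction type this road is the better one. The chosen plan sets against it that the future aldehyde carbon is marked by boron from the moment the ring forms, and that ring and both centres arise in one catalytic step. Alternative 1 is kept as the fallback for the key step.

**Alternative 2:** The cut is C7a–O1. The precursor is the open-chain anti-diol A3, an aryl fluoride with the acetyl group para to fluorine. In the forward step, base generates the C2 alkoxide, which displaces fluoride and closes the ring to A4.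
- Merits: the substitution is activated and reliable, only the C2 oxygen can reach the ipso carbon, the hydroxymethyl carbon is already in place, and the anti-diol gives the trans ring directly with no inversion.
- Weak points: A3 has to be built by a stoichiometric anti-selective alkoxyallylation or aldol on a fluorobenzaldehyde whose ketone must be masked. Two free hydroxyls meet base, an extra silyl group must be handled, and the count rises to about thirteen steps.
- Comparison: the stereochemical outcome is more predictable than that of the chosen key step, which is a real advantage. The chosen plan sets against it catalytic control, fewer steps and no protecting group on the ketone.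

**Alternative 3:** The cuts are C3a–C7a and C4–C5, so the benzene ring is made last. The precursor is the 3-alkoxy-6-acetylpyridazine A5 with a tethered terminal alkyne. On heating, the alkyne adds across C3 and C6, N2 is lost, and A6 results.
- Merits: the substitution pattern of the arene is fixed by the tether, and the acetate and the protected hydroxymethyl group are already present.
- Weak points: alkoxypyridazines are poor dienes and need high temperature. Under such heat the propargylic acetate can rearrange, and the allyl heteroaryl ether can undergo a Claisen-type shift that destroys C2. Both stereocentres must still be made beforehand in an open chain, so the stereochemical problem is only moved.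
- Comparison: it solves a regiochemical problem that this target does not have, since the 1,2,4-substituted arene is commercial. It is the longest and the least safe of the four.

Key step: step 6

Assumption: which antipode of the bisphosphine gives the 2R series cannot be derived for this substrate; the Ph-BPE enantiomer is chosen by trial, with nothing else changed.

Abbreviations in names: TBSO = tert-butyldimethylsilyloxy; Bpin = 4,4,5,5-tetramethyl-1,3,2-dioxaborolan-2-yl.

## Route

Step 1
Reactants: 1 3-bromo-4-hydroxyacetophenone; 2 propargyl bromide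
Product: 3 1-[3-bromo-4-(prop-2-yn-1-yloxy)phenyl]ethanone
Conditions: K2CO3, acetone, reflux
Reagents that add atoms: none
Why: Williamson ether synthesis; the phenoxide is the only nucleophile that K2CO3 generates, and the primary propargylic bromide is displaced cleanly.

Step 2
Reactants: 3 1-[3-bromo-4-(prop-2-yn-1-yloxy)phenyl]ethanone
Product: 4 (1R)-1-[3-bromo-4-(prop-2-yn-1-yloxy)phenyl]ethanol
Conditions: RuCl(p-cymene)[(R,R)-TsDPEN] (1 mol%), HCO2H/Et3N (5:2), rt
Reagents that add atoms: none
Why: Noyori asymmetric transfer hydrogenation of an aryl methyl ketone; the (R,R) catalyst delivers hydride and proton through its six-membered transition state to give the (R)-carbinol, and the remote alkyne and the aryl bromide are not touched by the saturated ruthenium hydride.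

Step 3
Reactants: 4 (1R)-1-[3-bromo-4-(prop-2-yn-1-yloxy)phenyl]ethanol
Product: 5 {(1R)-1-[3-bromo-4-(prop-2-yn-1-yloxy)phenyl]ethoxy}(tert-butyl)dimethylsilane
Conditions: TBSCl, imidazole, DMF, rt
Reagents that add atoms: tert-butyldimethylsilyl chloride, CC(C)(C)[Si](C)(C)Cl
Why: Standard silylation of a secondary alcohol; the TBS ether is stable to alkoxide, organolithium and copper boryl reagents.

Step 4
Reactants: 5 {(1R)-1-[3-bromo-4-(prop-2-yn-1-yloxy)phenyl]ethoxy}(tert-butyl)dimethylsilane
Product: 6 {(1R)-1-[3-bromo-4-(propa-1,2-dien-1-yloxy)phenyl]ethoxy}(tert-butyl)dimethylsilane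
Conditions: KOtBu (0.3 equiv), THF, 0 °C to rt
Reagents that add atoms: none
Why: Base-mediated propargyl-to-allenyl ether isomerisation, the usual preparation of aryloxyallenes; catalytic alkoxide at room temperature stops at the allene and leaves the silyl ether and the aryl bromide alone.

Step 5
Reactants: 6 {(1R)-1-[3-bromo-4-(propa-1,2-dien-1-yloxy)phenyl]ethoxy}(tert-butyl)dimethylsilane
Product: 8 5-[(1R)-1-(TBSO)ethyl]-2-(propa-1,2-dien-1-yloxy)benzaldehyde, via aryllithium 7 (not isolated)
Conditions: t-BuLi (2.1 equiv), Et2O, −78 °C; DMF, −78 to −40 °C; aq NH4Cl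
Reagents that add atoms: N,N-dimethylformamide, CN(C)C=O
Why: Bromine–lithium exchange followed by Bouveault formylation; exchange with t-BuLi at −78 °C is much faster than deprotonation of the allene, and the aryllithium is trapped by DMF before it can act as a base.

Step 6
Reactants: 8 5-[(1R)-1-(TBSO)ethyl]-2-(propa-1,2-dien-1-yloxy)benzaldehyde; 9 bis(pinacolato)diboron
Product: 11 (2R,3R)-5-[(1R)-1-(TBSO)ethyl]-2-[1-(Bpin)ethenyl]-2,3-dihydro-1-benzofuran-3-ol (2,3-cis), via O-boryl ether 10 (not isolated)
Conditions: CuCl (5 mol%), Ph-BPE (6 mol%, whichever antipode leads to the 2R series), NaOtBu (20 mol%), THF, 0 °C to rt; pH 7 buffer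
Reagents that add atoms: none
Why: Proposed new method: a bisphosphine-bound monovalent copper boryl, formed from CuCl, NaOtBu and 9, should add across the terminal double bond of the allene of 8 from the face away from the aryloxy group, putting boron on the central carbon and copper on CH2 and so giving the Z-configured 2-boryl-3-aryloxyallylcopper. This species attacks the ortho aldehyde through its oxygen-bearing carbon in a closed six-membered transition state, forming C2–C3 in a 5-exo-trig closure; the copper alkoxide then turns over with 9 to give the O-boryl ether 10, which is hydrolysed on work-up. The closest known reaction type is the copper-catalysed borylative coupling of alkyl- and aryl-substituted allenes with aldehydes and ketones, including cyclisations of carbon-tethered allenyl ketones; an allene that carries the ring oxygen on its reacting carbon has not been used. C2 is set by the face of the allyl unit that the chiral bisphosphine presents to the aldehyde, with no help from the remote side-chain centre. C3 follows from C2 through the Z geometry: the aryloxy group sits axial in the chair, the flat benzo ring accommodates the resulting small C2–C3 torsion, and the hydroxyl ends up cis to the alkenyl group, as in known cyclisations of 2-metalloallyl species onto tethered aldehydes. The step needs borylcupration of the allene in preference to boryl addition to the aldehyde, closure through the oxygen-bearing carbon and not through CH2, and one enantiomer at C2. The electron-rich allene, the ortho tether (five-membered closure against seven-membered) and the ligand are relied on for these three. The cis relationship is accepted by design, because C3 is a carbinol centre that step 7 inverts.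

Step 7
Reactants: 11 (2R,3R)-5-[(1R)-1-(TBSO)ethyl]-2-[1-(Bpin)ethenyl]-2,3-dihydro-1-benzofuran-3-ol
Product: 12 (2R,3S)-5-[(1R)-1-(TBSO)ethyl]-2-[1-(Bpin)ethenyl]-2,3-dihydro-1-benzofuran-3-yl acetate (2,3-trans)
Conditions: PPh3, DIAD, AcOH, toluene, 0 °C to rt
Reagents that add atoms: acetic acid, CC(=O)O
Why: Mitsunobu esterification; acetate displaces the alkoxyphosphonium group from the face opposite the C2 substituent, which is the open face, so C3 is inverted to S and the acetate is installed in the same operation.

Step 8
Reactants: 12 (2R,3S)-5-[(1R)-1-(TBSO)ethyl]-2-[1-(Bpin)ethenyl]-2,3-dihydro-1-benzofuran-3-yl acetate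
Product: 13 (2R,3S)-5-[(1R)-1-hydroxyethyl]-2-[1-(Bpin)ethenyl]-2,3-dihydro-1-benzofuran-3-yl acetate
Conditions: HF·pyridine, pyridine, THF, 0 °C to rt
Reagents that add atoms: none
Why: Fluoride-mediated desilylation under buffered, non-solvolytic conditions; the benzylic acetate, the para-alkoxybenzylic carbinol and the pinacol boronate should all survive.

Step 9
Reactants: 13 (2R,3S)-5-[(1R)-1-hydroxyethyl]-2-[1-(Bpin)ethenyl]-2,3-dihydro-1-benzofuran-3-yl acetate; 14 angelic acid
Product: 16 (1R)-1-{(2R,3S)-3-acetoxy-2-[1-(Bpin)ethenyl]-2,3-dihydro-1-benzofuran-5-yl}ethyl (2Z)-2-methylbut-2-enoate, via mixed anhydride 15 (not isolated)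
Conditions: 2,4,6-Cl3C6H2COCl, Et3N, toluene, rt; then 13, 80 °C
Reagents that add atoms: none
Why: Yamaguchi mixed-anhydride esterification run without DMAP, the established way to make angelates without Z-to-E isomerisation; the alcohol attacks the less hindered angeloyl carbonyl of 15, and no base-sensitive group other than the esters is present.

Step 10
Reactants: 16 (1R)-1-{(2R,3S)-3-acetoxy-2-[1-(Bpin)ethenyl]-2,3-dihydro-1-benzofuran-5-yl}ethyl (2Z)-2-methylbut-2-enoate
Product: 18 (1R)-1-[(2R,3S)-3-acetoxy-2-(3-hydroxyprop-1-en-2-yl)-2,3-dihydro-1-benzofuran-5-yl]ethyl (2Z)-2-methylbut-2-enoate, via allylboronate 17 (not isolated)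
Conditions: ICH2Cl, n-BuLi, THF, −78 °C to rt; then NaBO3·4H2O, THF/H2O, rt
Reagents that add atoms: chloroiodomethane, ClCI; sodium perborate, [Na+].[O-]OB=O
Why: Matteson homologation followed by C–B oxidation; chloromethyllithium made in the presence of the boronate is captured at boron, the alkenyl group migrates to carbon with loss of chloride, and perborate converts the allylboronate to the primary allylic alcohol without allylic shift and under conditions that esters tolerate.

Step 11
Reactants: 18 (1R)-1-[(2R,3S)-3-acetoxy-2-(3-hydroxyprop-1-en-2-yl)-2,3-dihydro-1-benzofuran-5-yl]ethyl (2Z)-2-methylbut-2-enoate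
Product: 19 (1R)-1-[(2R,3S)-3-acetoxy-2-(3-oxoprop-1-en-2-yl)-2,3-dihydro-1-benzofuran-5-yl]ethyl (2Z)-2-methylbut-2-enoate
Conditions: Dess–Martin periodinane, NaHCO3, CH2Cl2, 0 °C to rt
Reagents that add atoms: none
Why: Dess–Martin oxidation of a primary allylic alcohol; the conditions are neutral and free of nucleophiles, so the enal is formed only at the end and meets nothing that could add to it or open the ring.

## Compound list

1 | 1-(3-bromo-4-hydroxyphenyl)ethanone (3-bromo-4-hydroxyacetophenone) | CC(=O)c1ccc(O)c(Br)c1 | starting material
2 | 3-bromoprop-1-yne (propargyl bromide) | C#CCBr | starting material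
3 | 1-[3-bromo-4-(prop-2-yn-1-yloxy)phenyl]ethanone | CC(=O)c1ccc(OCC#C)c(Br)c1 | intermediate
4 | (1R)-1-[3-bromo-4-(prop-2-yn-1-yloxy)phenyl]ethanol | C[C@@H](O)c1ccc(OCC#C)c(Br)c1 | intermediate
5 | {(1R)-1-[3-bromo-4-(prop-2-yn-1-yloxy)phenyl]ethoxy}(tert-butyl)dimethylsilane | C#CCOc1ccc([C@@H](C)O[Si](C)(C)C(C)(C)C)cc1Br | intermediate
6 | {(1R)-1-[3-bromo-4-(propa-1,2-dien-1-yloxy)phenyl]ethoxy}(tert-butyl)dimethylsilane | C=C=COc1ccc([C@@H](C)O[Si](C)(C)C(C)(C)C)cc1Br | intermediate
7 | {5-[(1R)-1-(TBSO)ethyl]-2-(propa-1,2-dien-1-yloxy)phenyl}lithium | C=C=COc1ccc([C@@H](C)O[Si](C)(C)C(C)(C)C)cc1[Li] | intermediate (not isolated)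
8 | 5-[(1R)-1-(TBSO)ethyl]-2-(propa-1,2-dien-1-yloxy)benzaldehyde | C=C=COc1ccc([C@@H](C)O[Si](C)(C)C(C)(C)C)cc1C=O | intermediate
9 | bis(pinacolato)diboron | CC1(C)OB(OC1(C)C)B1OC(C)(C)C(C)(C)O1 | starting material
10 | 2-({(2R,3R)-5-[(1R)-1-(TBSO)ethyl]-2-[1-(Bpin)ethenyl]-2,3-dihydro-1-benzofuran-3-yl}oxy)-4,4,5,5-tetramethyl-1,3,2-dioxaborolane | C=C(B1OC(C)(C)C(C)(C)O1)[C@H]1Oc2ccc([C@@H](C)O[Si](C)(C)C(C)(C)C)cc2[C@H]1OB1OC(C)(C)C(C)(C)O1 | intermediate (not isolated)
11 | (2R,3R)-5-[(1R)-1-(TBSO)ethyl]-2-[1-(Bpin)ethenyl]-2,3-dihydro-1-benzofuran-3-ol (2,3-cis) | C=C(B1OC(C)(C)C(C)(C)O1)[C@H]1Oc2ccc([C@@H](C)O[Si](C)(C)C(C)(C)C)cc2[C@H]1O | intermediate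
12 | (2R,3S)-5-[(1R)-1-(TBSO)ethyl]-2-[1-(Bpin)ethenyl]-2,3-dihydro-1-benzofuran-3-yl acetate (2,3-trans) | C=C(B1OC(C)(C)C(C)(C)O1)[C@H]1Oc2ccc([C@@H](C)O[Si](C)(C)C(C)(C)C)cc2[C@@H]1OC(C)=O | intermediate
13 | (2R,3S)-5-[(1R)-1-hydroxyethyl]-2-[1-(Bpin)ethenyl]-2,3-dihydro-1-benzofuran-3-yl acetate | C=C(B1OC(C)(C)C(C)(C)O1)[C@H]1Oc2ccc([C@@H](C)O)cc2[C@@H]1OC(C)=O | intermediate
14 | (2Z)-2-methylbut-2-enoic acid (angelic acid) | C/C=C(/C)C(=O)O | starting material
15 | (2Z)-2-methylbut-2-enoic 2,4,6-trichlorobenzoic anhydride | C/C=C(/C)C(=O)OC(=O)c1c(Cl)cc(Cl)cc1Cl | intermediate (not isolated)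
16 | (1R)-1-{(2R,3S)-3-acetoxy-2-[1-(Bpin)ethenyl]-2,3-dihydro-1-benzofuran-5-yl}ethyl (2Z)-2-methylbut-2-enoate | C=C(B1OC(C)(C)C(C)(C)O1)[C@H]1Oc2ccc([C@@H](C)OC(=O)/C(C)=C\C)cc2[C@@H]1OC(C)=O | intermediate
17 | (1R)-1-{(2R,3S)-3-acetoxy-2-[3-(Bpin)prop-1-en-2-yl]-2,3-dihydro-1-benzofuran-5-yl}ethyl (2Z)-2-methylbut-2-enoate | C=C(CB1OC(C)(C)C(C)(C)O1)[C@H]1Oc2ccc([C@@H](C)OC(=O)/C(C)=C\C)cc2[C@@H]1OC(C)=O | intermediate (not isolated)
18 | (1R)-1-[(2R,3S)-3-acetoxy-2-(3-hydroxyprop-1-en-2-yl)-2,3-dihydro-1-benzofuran-5-yl]ethyl (2Z)-2-methylbut-2-enoate | C=C(CO)[C@H]1Oc2ccc([C@@H](C)OC(=O)/C(C)=C\C)cc2[C@@H]1OC(C)=O | intermediate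
19 | (1R)-1-[(2R,3S)-3-acetoxy-2-(3-oxoprop-1-en-2-yl)-2,3-dihydro-1-benzofuran-5-yl]ethyl (2Z)-2-methylbut-2-enoate | C=C(C=O)[C@H]1Oc2ccc([C@@H](C)OC(=O)/C(C)=C\C)cc2[C@@H]1OC(C)=O | target

## Step count and least certain steps

Total: 11 steps. Longest linear sequence: 11 steps, from 1 to 19.

**Step 6 (key step, new method).** The most likely failure is addition of the copper boryl to the aldehyde carbonyl in competition with borylcupration of the allene. The second is loss of facial control at C2, because the aryloxy oxygen can bind copper and loosen the ligand's grip. Either leaves no usable ring compound. The fallback abandons the allene and uses known reactions only; it sets out from 1 and comes back at 18.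
- Heck reaction of 1 with 2-methylbut-3-en-2-ol (Pd(OAc)2, P(o-tol)3, Et3N, DMF) should give (E)-1-[4-hydroxy-3-(3-hydroxy-3-methylbut-1-en-1-yl)phenyl]ethanone F1.
- Acid-catalysed cyclodehydration should close it to 1-(2,2-dimethyl-2H-chromen-6-yl)ethanone F2.
- Jacobsen epoxidation with (R,R)-[N,N'-bis(3,5-di-tert-butylsalicylidene)cyclohexane-1,2-diamine]MnCl and NaOCl, using the antipode that gives the 3R,4R oxide, should give (3R,4R)-6-acetyl-3,4-epoxy-2,2-dimethylchromane F3.
- Opening at the benzylic carbon with acetate in acetic acid should give (3R,4S)-6-acetyl-3-hydroxy-2,2-dimethyl-3,4-dihydro-2H-chromen-4-yl acetate F4.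
- Tf2O with a hindered pyridine base should trigger the oxygen shift and proton loss to (2R,3S)-5-acetyl-2-(prop-1-en-2-yl)-2,3-dihydro-1-benzofuran-3-yl acetate F5.
- Transfer hydrogenation as in step 2 should give (2R,3S)-5-[(1R)-1-hydroxyethyl]-2-(prop-1-en-2-yl)-2,3-dihydro-1-benzofuran-3-yl acetate F6.
- Esterification with 14 as in step 9 should give (1R)-1-[(2R,3S)-3-acetoxy-2-(prop-1-en-2-yl)-2,3-dihydro-1-benzofuran-5-yl]ethyl (2Z)-2-methylbut-2-enoate F7.
- Allylic oxidation of the isopropenyl methyl group with catalytic SeO2 and t-BuOOH should give 18, and step 11 follows.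

**Step 10.** Chloromethyllithium may add to the acetate carbonyl, or deprotonate the acetate, in competition with capture by boron. The aryloxide on C2 may also be expelled from the boron ate complex before the 1,2-shift. The fallback brings in the carbon without any carbanion; it sets out from 16 and comes back at 18. Iododeboronation with NaI and TsN(Cl)Na in aqueous THF should give (1R)-1-[(2S,3S)-3-acetoxy-2-(1-iodoethenyl)-2,3-dihydro-1-benzofuran-5-yl]ethyl (2Z)-2-methylbut-2-enoate F8. The C2 descriptor changes only because iodine raises the priority of the alkenyl carbon; the geometry is unchanged. Stille coupling of F8 with Bu3SnCH2OH under Pd(PPh3)4 in toluene should give 18.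

**Step 7.** The activated C3 oxygen may be lost together with the anti C2 hydrogen, aromatising the ring to a benzofuran, because acetic acid is a weak pronucleophile and intercepts the alkoxyphosphonium ion slowly. The fallback separates inversion from acetylation; it sets out from 11 and comes back at 12.
- Mitsunobu reaction with 4-nitrobenzoic acid, which traps the phosphonium ion faster, should give (2R,3S)-5-[(1R)-1-(TBSO)ethyl]-2-[1-(Bpin)ethenyl]-2,3-dihydro-1-benzofuran-3-yl 4-nitrobenzoate F9.
- K2CO3 in methanol should release (2R,3S)-5-[(1R)-1-(TBSO)ethyl]-2-[1-(Bpin)ethenyl]-2,3-dihydro-1-benzofuran-3-ol F10.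
- Ac2O in pyridine should give 12 with retention.
- F10 is also what step 6 would deliver if the closure went trans; in that case it would be acetylated directly.

**Step 5.** The allenyl ether may be deprotonated at its oxygen-bearing carbon by t-BuLi, or by the aryllithium once formed, in competition with exchange and formylation. The fallback formylates before the allene exists; it sets out from 5 and comes back at 8. n-BuLi (1 equiv) turns the alkyne into its acetylide, t-BuLi then exchanges the bromide, and DMF at −78 °C with a cold quench formylates only the aryllithium, giving 5-[(1R)-1-(TBSO)ethyl]-2-(prop-2-yn-1-yloxy)benzaldehyde F11. Catalytic KOtBu in THF at 0 °C should then isomerise the propargyl ether of this aldehyde, which has no α-hydrogen, to 8.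

## Further compounds

F1 | step 6 | (E)-1-[4-hydroxy-3-(3-hydroxy-3-methylbut-1-en-1-yl)phenyl]ethanone | CC(=O)c1ccc(O)c(/C=C/C(C)(C)O)c1
F2 | step 6 | 1-(2,2-dimethyl-2H-chromen-6-yl)ethanone | CC(=O)c1ccc2OC(C)(C)C=Cc2c1
F3 | step 6 | (3R,4R)-6-acetyl-3,4-epoxy-2,2-dimethylchromane | CC1(C)Oc2ccc(C(C)=O)cc2[C@H]3O[C@@H]13
F4 | step 6 | (3R,4S)-6-acetyl-3-hydroxy-2,2-dimethyl-3,4-dihydro-2H-chromen-4-yl acetate | CC1(C)Oc2ccc(C(C)=O)cc2[C@H](OC(C)=O)[C@H]1O
F5 | step 6 | (2R,3S)-5-acetyl-2-(prop-1-en-2-yl)-2,3-dihydro-1-benzofuran-3-yl acetate | C=C(C)[C@H]1Oc2ccc(C(C)=O)cc2[C@@H]1OC(C)=O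
F6 | step 6 | (2R,3S)-5-[(1R)-1-hydroxyethyl]-2-(prop-1-en-2-yl)-2,3-dihydro-1-benzofuran-3-yl acetate | C=C(C)[C@H]1Oc2ccc([C@@H](C)O)cc2[C@@H]1OC(C)=O
F7 | step 6 | (1R)-1-[(2R,3S)-3-acetoxy-2-(prop-1-en-2-yl)-2,3-dihydro-1-benzofuran-5-yl]ethyl (2Z)-2-methylbut-2-enoate | C=C(C)[C@H]1Oc2ccc([C@@H](C)OC(=O)/C(C)=C\C)cc2[C@@H]1OC(C)=O
F8 | step 10 | (1R)-1-[(2S,3S)-3-acetoxy-2-(1-iodoethenyl)-2,3-dihydro-1-benzofuran-5-yl]ethyl (2Z)-2-methylbut-2-enoate | C=C(I)[C@H]1Oc2ccc([C@@H](C)OC(=O)/C(C)=C\C)cc2[C@@H]1OC(C)=O
F9 | step 7 | (2R,3S)-5-[(1R)-1-(TBSO)ethyl]-2-[1-(Bpin)ethenyl]-2,3-dihydro-1-benzofuran-3-yl 4-nitrobenzoate | C=C(B1OC(C)(C)C(C)(C)O1)[C@H]1Oc2ccc([C@@H](C)O[Si](C)(C)C(C)(C)C)cc2[C@@H]1OC(=O)c1ccc([N+](=O)[O-])cc1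
F10 | step 7 | (2R,3S)-5-[(1R)-1-(TBSO)ethyl]-2-[1-(Bpin)ethenyl]-2,3-dihydro-1-benzofuran-3-ol | C=C(B1OC(C)(C)C(C)(C)O1)[C@H]1Oc2ccc([C@@H](C)O[Si](C)(C)C(C)(C)C)cc2[C@@H]1O
F11 | step 5 | 5-[(1R)-1-(TBSO)ethyl]-2-(prop-2-yn-1-yloxy)benzaldehyde | C#CCOc1ccc([C@@H](C)O[Si](C)(C)C(C)(C)C)cc1C=O
A1 | alternative 1 | (3R,4S)-6-acetyl-3-hydroxy-2,2-dimethyl-3,4-dihydro-2H-chromen-4-yl acetate | CC1(C)Oc2ccc(C(C)=O)cc2[C@H](OC(C)=O)[C@H]1O
A2 | alternative 1 | (2R,3S)-5-acetyl-2-(prop-1-en-2-yl)-2,3-dihydro-1-benzofuran-3-yl acetate | C=C(C)[C@H]1Oc2ccc(C(C)=O)cc2[C@@H]1OC(C)=O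
A3 | alternative 2 | 1-{3-[(1S,2R)-3-[(tert-butyldiphenylsilyloxy)methyl]-1,2-dihydroxybut-3-en-1-yl]-4-fluorophenyl}ethanone | C=C(CO[Si](c1ccccc1)(c1ccccc1)C(C)(C)C)[C@@H](O)[C@@H](O)c1cc(C(C)=O)ccc1F
A4 | alternative 2 | 1-[(2R,3S)-2-[3-(tert-butyldiphenylsilyloxy)prop-1-en-2-yl]-3-hydroxy-2,3-dihydro-1-benzofuran-5-yl]ethanone | C=C(CO[Si](c1ccccc1)(c1ccccc1)C(C)(C)C)[C@H]1Oc2ccc(C(C)=O)cc2[C@@H]1O
A5 | alternative 3 | (3S,4R)-4-[(6-acetylpyridazin-3-yl)oxy]-5-[(tert-butyldimethylsilyloxy)methyl]hex-5-en-1-yn-3-yl acetate | C=C(CO[Si](C)(C)C(C)(C)C)[C@@H](Oc1ccc(C(C)=O)nn1)[C@@H](OC(C)=O)C#C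
A6 | alternative 3 | (2R,3S)-5-acetyl-2-[3-(tert-butyldimethylsilyloxy)prop-1-en-2-yl]-2,3-dihydro-1-benzofuran-3-yl acetate | C=C(CO[Si](C)(C)C(C)(C)C)[C@H]1Oc2ccc(C(C)=O)cc2[C@@H]1OC(C)=O
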